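## Retrosynthetic overview

(Chain atoms C1–C7 of the hept-2-enoate; ring atoms C1′–C6′.)

1. The C4 acetate comes from the C4 alcohol. The C2–homoprenyl bond comes from a B-alkyl Suzuki coupling on a (2Z)-2-iodo enoate, made by trans-hydroalumination/iodination of a γ-hydroxy ynoate.
2. The C3–C4 bond comes from catalyst-controlled addition of methyl propiolate to a C4 aldehyde; this sets C4.
3. Key step: C5 and C4 are grown onto C6 by two consecutive 1,2-shifts of the C6 carbon from boron to carbon (stereoretentive 1,2-metallate rearrangements) starting from a secondary boronic ester.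
4. The C6–C1′ bond and both configurations come from a copper hydride hydroallylation of vinyl-Bpin with an enantiopure vinyl oxirane (anti-SN2′; new method).
5. Rings: the only ring is bought as 1-methylcyclohexa-1,3-diene and made chiral by Shi epoxidation; no ring is formed in the route.

Assumption: 1-methylcyclohexa-1,3-diene is taken as purchasable, and the pinacol unit of vinyl-Bpin is counted as a protecting group on boron.

## Route

Step 1
Reactants: 1 1-methylcyclohexa-1,3-diene
Product: 2 (1R,6S)-6-methyl-7-oxabicyclo[4.1.0]hept-2-ene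
Conditions: D-fructose-derived Shi ketone (30 mol %), KHSO5, K2CO3, Bu4NHSO4, MeCN/CH2(OMe)2/aq. Na2B4O7–Na2(EDTA) buffer (pH 10.5), 0 °C
Reagents that add atoms: potassium peroxymonosulfate, [K+].[O-]S(=O)(=O)OO
Why: Shi asymmetric epoxidation: the chiral dioxirane attacks the more electron-rich trisubstituted alkene (cis-disubstituted alkenes are poor substrates for this ketone) through the spiro transition state, in the same facial sense that gives (R,R)-1-phenylcyclohexene oxide, which here is the (1R,6S) oxide; the basic medium protects the acid-labile vinyl oxirane.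

Step 2
Reactants: 2 (1R,6S)-6-methyl-7-oxabicyclo[4.1.0]hept-2-ene; 3 vinylboronic acid pinacol ester
Product: 5 (1S,4R)-1-methyl-4-[(1S)-1-(4,4,5,5-tetramethyl-1,3,2-dioxaborolan-2-yl)ethyl]cyclohex-2-en-1-ol, via silyl ether 4 (not isolated)
Conditions: Cu(OAc)2 (5 mol %), (S)-DTBM-SEGPHOS (5.5 mol %), (MeO)2MeSiH, THF, rt, slow addition of 2; then MeOH, K2CO3 (cat.), 0 °C
Reagents that add atoms: none
Why: Proposed new method: copper hydride hydroallylation of an alkenyl boronate with a cyclic vinyl oxirane as the allyl electrophile. The ligated copper hydride adds across 3 with copper on the boron-bearing carbon (α-boryl stabilisation), and the ligand sets this centre (1S on the ethyl group, intended sense; the antipodal ligand gives the epimer), which is the spatial equivalent of C6 (R) of the target. The α-boryl alkylcopper then attacks the alkene terminus of 2 anti to the allylic C–O bond (anti-SN2′ oxidative addition, C–C reductive elimination with retention), which places the side chain trans to the tertiary OH and fixes ring C4 (R). The tertiary copper alkoxide is turned over by the silane. Closest known reactions: copper hydride hydroallylation of alkenyl boronates with allylic phosphates, and copper-mediated anti-SN2′ opening of cyclic vinyl oxiranes by alkyl Grignard reagents.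

Step 3
Reactants: 5 (1S,4R)-1-methyl-4-[(1S)-1-(4,4,5,5-tetramethyl-1,3,2-dioxaborolan-2-yl)ethyl]cyclohex-2-en-1-ol
Product: 8 (3R)-3-[(1R,4S)-4-hydroxy-4-methylcyclohex-2-en-1-yl]butanal, via homologated boronic ester 6 (not isolated), via chloro boronic ester 7 (not isolated)
Conditions: NaH, THF, 0 °C; BrCH2Cl, n-BuLi, −78 °C to rt; then CH2Cl2, LiN(i-Pr)2, −78 °C to rt; then 30% H2O2, aq. NaHCO3, 0 °C
Reagents that add atoms: bromochloromethane, ClCBr; dichloromethane, ClCCl; hydrogen peroxide, OO
Why: Matteson homologation run twice in one pot: each lithium carbenoid adds to boron and the carbon–boron bond shifts 1,2 onto the carbenoid carbon with loss of chloride and full retention at the migrating stereocentre, so the C–B centre of 5 becomes the C-methyl centre C6 (R) while C5 and C4 are built; peroxide oxidation of the α-chloro boronate gives the aldehyde.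

Step 4
Reactants: 8 (3R)-3-[(1R,4S)-4-hydroxy-4-methylcyclohex-2-en-1-yl]butanal; 9 methyl propiolate
Product: 11 methyl (4R,6R)-4-hydroxy-6-[(1R,4S)-4-hydroxy-4-methylcyclohex-2-en-1-yl]hept-2-ynoate, via alkynylzinc 10 (not isolated)
Conditions: (S)-BINOL (40 mol %), Et2Zn, HMPA, CH2Cl2, rt, 16 h; Ti(Oi-Pr)4, then 8, rt
Reagents that add atoms: none
Why: BINOL/Ti(Oi-Pr)4-mediated asymmetric alkynylzinc addition: the (S)-BINOL titanium complex is expected to deliver the zinc acetylide of 9 to the Si face of the unhindered aliphatic aldehyde, setting C4 (R) under catalyst control (the remote C6 centre exerts little bias), while excess Et2Zn masks the tertiary alcohol as its zinc alkoxide.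

Step 5
Reactants: 11 methyl (4R,6R)-4-hydroxy-6-[(1R,4S)-4-hydroxy-4-methylcyclohex-2-en-1-yl]hept-2-ynoate
Product: 13 methyl (2Z,4R,6R)-4-hydroxy-6-[(1R,4S)-4-hydroxy-4-methylcyclohex-2-en-1-yl]-2-iodohept-2-enoate, via vinylalanate 12 (not isolated)
Conditions: NaAlH2(OCH2CH2OMe)2 (3 equiv), THF, −78 °C; then I2, −78 to 0 °C; aq. KNaC4H4O6/Na2S2O3 work-up
Reagents that add atoms: iodine, II
Why: Hydroxyl-directed trans-hydroalumination: the alkoxyaluminium hydride puts hydride on C3 and leaves aluminium on C2 cis to the carbinol carbon in a five-membered chelate, and iodinolysis with retention gives the (2Z)-2-iodo enoate; no stereocentre is touched.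

Step 6
Reactants: 13 methyl (2Z,4R,6R)-4-hydroxy-6-[(1R,4S)-4-hydroxy-4-methylcyclohex-2-en-1-yl]-2-iodohept-2-enoate; 14 4-methylpenta-1,3-diene
Product: 16 methyl (2E,4R,6R)-4-hydroxy-6-[(1R,4S)-4-hydroxy-4-methylcyclohex-2-en-1-yl]-2-(4-methylpent-3-en-1-yl)hept-2-enoate, via alkylborane 15 (not isolated)
Conditions: 14, 9-BBN-H dimer, THF, 0 °C to rt; then 13, Pd(dppf)Cl2 (5 mol %), AsPh3, Cs2CO3, DMF/H2O, rt
Reagents that add atoms: none
Why: 9-BBN hydroborates only the monosubstituted alkene of 14 (anti-Markovnikov), and the primary alkylborane undergoes B-alkyl Suzuki–Miyaura coupling with the vinyl iodide with retention of alkene geometry, so the homoprenyl chain ends cis to C4 and the ester trans to it (2E); free hydroxyls are tolerated.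

Step 7
Reactants: 16 methyl (2E,4R,6R)-4-hydroxy-6-[(1R,4S)-4-hydroxy-4-methylcyclohex-2-en-1-yl]-2-(4-methylpent-3-en-1-yl)hept-2-enoate
Product: 17 methyl (2E,4R,6R)-4-acetoxy-6-[(1R,4S)-4-hydroxy-4-methylcyclohex-2-en-1-yl]-2-(4-methylpent-3-en-1-yl)hept-2-enoate
Conditions: Ac2O (1.3 equiv), pyridine, DMAP (5 mol %), CH2Cl2, 0 °C
Reagents that add atoms: acetic anhydride, CC(=O)OC(C)=O
Why: DMAP-catalysed acylation is selective for the secondary allylic alcohol over the hindered tertiary allylic alcohol at 0 °C and touches no stereocentre, giving the target.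

## Compound list

1 | 1-methylcyclohexa-1,3-diene | CC1=CC=CCC1 | starting material
2 | (1R,6S)-6-methyl-7-oxabicyclo[4.1.0]hept-2-ene | C[C@]12CCC=C[C@H]1O2 | intermediate
3 | 4,4,5,5-tetramethyl-2-vinyl-1,3,2-dioxaborolane (vinylboronic acid pinacol ester; pinacol is the protecting group on boron) | C=CB1OC(C)(C)C(C)(C)O1 | starting material
4 | dimethoxy(methyl)silyl ether of 5 | CC1(C)OB(OC1(C)C)[C@@H](C)[C@@H]2C=C[C@@](C)(O[Si](C)(OC)OC)CC2 | intermediate
5 | (1S,4R)-1-methyl-4-[(1S)-1-(4,4,5,5-tetramethyl-1,3,2-dioxaborolan-2-yl)ethyl]cyclohex-2-en-1-ol | CC1(C)OB(OC1(C)C)[C@@H](C)[C@@H]2C=C[C@@](C)(O)CC2 | intermediate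
6 | (1S,4R)-1-methyl-4-[(2R)-1-(4,4,5,5-tetramethyl-1,3,2-dioxaborolan-2-yl)propan-2-yl]cyclohex-2-en-1-ol (alkoxide in the flask) | CC1(C)OB(OC1(C)C)C[C@@H](C)[C@@H]2C=C[C@@](C)(O)CC2 | intermediate
7 | (1S,4R)-4-[(2R)-4-chloro-4-(4,4,5,5-tetramethyl-1,3,2-dioxaborolan-2-yl)butan-2-yl]-1-methylcyclohex-2-en-1-ol (both epimers at the chloro carbon; alkoxide in the flask) | CC1(C)OB(OC1(C)C)C(Cl)C[C@@H](C)[C@@H]2C=C[C@@](C)(O)CC2 | intermediate
8 | (3R)-3-[(1R,4S)-4-hydroxy-4-methylcyclohex-2-en-1-yl]butanal | O=CC[C@@H](C)[C@@H]1C=C[C@@](C)(O)CC1 | intermediate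
9 | methyl propiolate (methyl prop-2-ynoate) | C#CC(=O)OC | starting material
10 | ethyl(3-methoxy-3-oxoprop-1-yn-1-yl)zinc | CC[Zn]C#CC(=O)OC | intermediate
11 | methyl (4R,6R)-4-hydroxy-6-[(1R,4S)-4-hydroxy-4-methylcyclohex-2-en-1-yl]hept-2-ynoate | COC(=O)C#C[C@@H](C[C@@H](C)[C@@H]1C=C[C@@](C)(O)CC1)O | intermediate
12 | disodium salt of the cyclic vinylalanate: aluminium bound to C2 and to the C4 oxygen (five-membered chelate), two 2-methoxyethoxy ligands, tertiary alkoxide (idealised) | COC(=O)C1=C[C@@H](C[C@@H](C)[C@@H]2C=C[C@@](C)([O-])CC2)O[Al-]1(OCCOC)OCCOC.[Na+].[Na+] | intermediate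
13 | methyl (2Z,4R,6R)-4-hydroxy-6-[(1R,4S)-4-hydroxy-4-methylcyclohex-2-en-1-yl]-2-iodohept-2-enoate | COC(=O)/C(I)=C/[C@@H](C[C@@H](C)[C@@H]1C=C[C@@](C)(O)CC1)O | intermediate
14 | 4-methylpenta-1,3-diene | CC(C)=CC=C | starting material
15 | 9-(4-methylpent-3-en-1-yl)-9-borabicyclo[3.3.1]nonane | CC(C)=CCCB1C2CCCC1CCC2 | intermediate
16 | methyl (2E,4R,6R)-4-hydroxy-6-[(1R,4S)-4-hydroxy-4-methylcyclohex-2-en-1-yl]-2-(4-methylpent-3-en-1-yl)hept-2-enoate | COC(=O)/C(=C/[C@@H](C[C@@H](C)[C@@H]1C=C[C@@](C)(O)CC1)O)CCC=C(C)C | intermediate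
17 | methyl (2E,4R,6R)-4-acetoxy-6-[(1R,4S)-4-hydroxy-4-methylcyclohex-2-en-1-yl]-2-(4-methylpent-3-en-1-yl)hept-2-enoate | COC(=O)/C(=C/[C@@H](C[C@@H](C)[C@@H]1C=C[C@@](C)(O)CC1)OC(C)=O)CCC=C(C)C | target

## Step count and risks

Total step count: 7. Longest linear sequence: 7 (1 → 2 → 5 → 8 → 11 → 13 → 16 → 17; 3, 9 and 14 are bought).

The three steps most likely to fail:

Step 2 (the new hydroallylation). The risks are direct SN2′ reduction of 2 by the copper hydride, a low diastereomer ratio, and the wrong sense of induction at the C–B carbon. The fallback uses known chemistry and sets out from 2. CuCl/Xantphos/NaOt-Bu-catalysed anti-SN2′ borylation with B2pin2 and MeOH in THF gives (1S,4S)-1-methyl-4-(4,4,5,5-tetramethyl-1,3,2-dioxaborolan-2-yl)cyclohex-2-en-1-ol F1. Its sodium alkoxide (NaH) is added at −78 °C in Et2O to (R)-1-lithioethyl N,N-diisopropylcarbamate, made from ethyl N,N-diisopropylcarbamate (ethanol plus i-Pr2NCOCl) with s-BuLi/(+)-sparteine. Warming with MgBr2·OEt2 triggers the 1,2-shift of the ring carbon from boron to carbon, with retention at the ring carbon and inversion at the carbenoid carbon, and the route is rejoined at 5.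

Step 3 (one-pot double homologation and oxidation). The risks are over-homologation, an incomplete second insertion on the alkoxide-bearing substrate, and aldol loss of 8. The fallback sets out from 5. Zweifel olefination (CH2=CHMgBr, THF/DMSO; I2; NaOMe, MeOH) gives (1S,4S)-4-[(2R)-but-3-en-2-yl]-1-methylcyclohex-2-en-1-ol F2. 9-BBN-H followed by H2O2/NaOH converts only the terminal alkene into (3R)-3-[(1R,4S)-4-hydroxy-4-methylcyclohex-2-en-1-yl]butan-1-ol F3. TEMPO/PhI(OAc)2 oxidises the primary alcohol only and returns 8.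

Step 4 (remote stereocontrol at C4). The risks are a modest diastereomer ratio, the wrong sense of induction at C4 and zinc-mediated side reactions of the enolisable aldehyde. The fallback sets out from 8. The lithium acetylide of 9 (LiN(SiMe3)2, THF, −78 °C) gives methyl (4RS,6R)-4-hydroxy-6-[(1R,4S)-4-hydroxy-4-methylcyclohex-2-en-1-yl]hept-2-ynoate F4. MnO2 in CH2Cl2 gives methyl (6R)-6-[(1R,4S)-4-hydroxy-4-methylcyclohex-2-en-1-yl]-4-oxohept-2-ynoate F5. Reduction with (R)-Me-CBS oxazaborolidine and catecholborane (toluene, −78 °C; the alkynyl arm acts as the small group) returns 11.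

Further compounds
F1 | step 2 | (1S,4S)-1-methyl-4-(4,4,5,5-tetramethyl-1,3,2-dioxaborolan-2-yl)cyclohex-2-en-1-ol | CC1(C)OB(OC1(C)C)[C@@H]2C=C[C@@](C)(O)CC2
F2 | step 3 | (1S,4S)-4-[(2R)-but-3-en-2-yl]-1-methylcyclohex-2-en-1-ol | C=C[C@@H](C)[C@@H]1C=C[C@@](C)(O)CC1
F3 | step 3 | (3R)-3-[(1R,4S)-4-hydroxy-4-methylcyclohex-2-en-1-yl]butan-1-ol | OCC[C@@H](C)[C@@H]1C=C[C@@](C)(O)CC1
F4 | step 4 | methyl (4RS,6R)-4-hydroxy-6-[(1R,4S)-4-hydroxy-4-methylcyclohex-2-en-1-yl]hept-2-ynoate | COC(=O)C#CC(O)C[C@@H](C)[C@@H]1C=C[C@@](C)(O)CC1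
F5 | step 4 | methyl (6R)-6-[(1R,4S)-4-hydroxy-4-methylcyclohex-2-en-1-yl]-4-oxohept-2-ynoate | COC(=O)C#CC(=O)C[C@@H](C)[C@@H]1C=C[C@@](C)(O)CC1
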